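**Retrosynthetic overview**

- Target quinone 17 is the oxidised form of hydroquinone 16, so the last step only adjusts oxidation state.
- The strategy rests on one feature of the single six-membered ring: C1(=O)–C2(OMe)–C3(H)–C4(=O) is a contiguous oxygenated four-carbon block that maps onto a squarate-derived cyclobutenedione, and C5(Me)=C6(C25H51) is a trisubstituted alkene unit.
- The only ring is formed in one step by thermal ring expansion of 4-alkenyl-4-hydroxycyclobutenone 13: the four-ring C(=O)–C(OH) bond breaks and the C4–C5 bond forms.
- 13 comes from alkenyllithium 12 (from bromide 8) and methyl semisquarate 11, which sets the C1–C6 bond; 11 comes from dimethyl squarate 9 in two steps.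
- 8 comes from (Z)-1,2-dibromobut-2-ene 5 (three steps from crotonaldehyde 1) and the Grignard reagent of 1-bromotetracosane 6.

Key step: step 8

Remark on the chemistry: the target has no stereocentre and no stereogenic double bond, so the given structure is a single achiral compound and no enantiocontrol is needed. Target ring numbering used throughout: C1 (C=O) lies between C2 (OMe) and C6 (pentacosyl); C3 is CH, C4 is C=O, C5 carries the methyl.

**Route**

Step 1
Reactants: 1 (E)-but-2-enal (crotonaldehyde)
Product: 3 (Z)-2-bromobut-2-enal, via 2,3-dibromobutanal 2 (not isolated)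
Conditions: Br2 (1.0 equiv), CH2Cl2, 0 °C; then Et3N (1.2 equiv), 0 °C → rt
Reagents that add atoms: bromine, BrBr
Why: Anti addition of bromine to the enal C=C followed by amine-induced E1cB loss of HBr (acidic α-H, β-bromide) is the standard bromination–dehydrobromination route to α-bromoenals, and the elimination should give the more stable isomer with CHO trans to CH3, i.e. (Z).

Step 2
Reactants: 3 (Z)-2-bromobut-2-enal
Product: 4 (Z)-2-bromobut-2-en-1-ol
Conditions: NaBH4, CeCl3·7H2O, MeOH, 0 °C
Reagents that add atoms: none
Why: Luche conditions reduce the aldehyde carbonyl in 1,2-fashion without touching the C=C or the vinylic C–Br bond, so the alkene geometry is carried through unchanged.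

Step 3
Reactants: 4 (Z)-2-bromobut-2-en-1-ol
Product: 5 (Z)-1,2-dibromobut-2-ene
Conditions: PBr3 (0.4 equiv), Et2O, 0 °C
Reagents that add atoms: phosphorus tribromide, BrP(Br)Br
Why: PBr3 converts the primary allylic alcohol into the bromide by SN2 displacement of the bromophosphite at the unhindered CH2, leaving the vinylic bromide and the (Z)-geometry untouched.

Step 4
Reactants: 6 1-bromotetracosane; 5 (Z)-1,2-dibromobut-2-ene
Product: 8 (Z)-3-bromooctacos-2-ene, via tetracosylmagnesium bromide 7 (not isolated)
Conditions: 6, Mg turnings (BrCH2CH2Br activation), THF, 50 °C; then rapid addition to 5 (1.2 equiv), Li2CuCl4 (3 mol %), THF, 0 °C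
Reagents that add atoms: none
Why: Grignard formation followed by Kochi-type copper-catalysed sp3–sp3 coupling should substitute the primary allylic bromide at the α-carbon (rapid Grignard addition in THF with Li2CuCl4 favours α- over γ-attack), while the vinylic C–Br bond is inert to copper catalysis at 0 °C and the trisubstituted alkene keeps its geometry.

Step 5
Reactants: 9 dimethyl squarate
Product: 10 4-hydroxy-2,3-dimethoxycyclobut-2-en-1-one (racemic, used crude)
Conditions: LiAlH(OtBu)3 (1.05 equiv), THF, −78 → −20 °C; cold 1 M HCl quench, EtOAc extraction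
Reagents that add atoms: none
Why: The bulky alkoxyaluminium hydride delivers a single hydride to one of the two equivalent ketone carbonyls of the squarate and does not reduce the resulting alkoxide further at low temperature (chemoselective 1,2-reduction); the new carbinol centre is racemic and is removed in step 6.

Step 6
Reactants: 10 4-hydroxy-2,3-dimethoxycyclobut-2-en-1-one
Product: 11 3-methoxycyclobut-3-ene-1,2-dione (methyl semisquarate)
Conditions: conc. HCl (cat.), CH2Cl2, rt → 40 °C; dry (Na2SO4), concentrate cold, use promptly
Reagents that add atoms: water, O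
Why: Acid ionises the allylic C4 hydroxyl to a methoxy-stabilised cyclobutenyl cation, water adds at the distal methoxy-bearing carbon and the hemiketal expels methanol, a net allylic transposition with ketal hydrolysis that is the established way to make alkyl semisquarates from squarate monoreduction products.

Step 7
Reactants: 8 (Z)-3-bromooctacos-2-ene; 11 3-methoxycyclobut-3-ene-1,2-dione
Product: 13 4-hydroxy-3-methoxy-4-[(Z)-octacos-2-en-3-yl]cyclobut-2-en-1-one (racemic), via (E)-octacos-2-en-3-yllithium 12 (not isolated)
Conditions: 8, t-BuLi (2.0 equiv), Et2O–THF, −78 → −50 °C (suspension clears as exchange proceeds); cannulate into 11 (1.2 equiv), THF, −78 °C; sat. aq. NH4Cl at −78 °C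
Reagents that add atoms: none
Why: Bromine–lithium exchange with t-BuLi proceeds with retention of alkene geometry (only the CIP descriptor changes), and the alkenyllithium should add in 1,2-fashion to the more electrophilic ketone carbonyl of 11 (C2, next to the methoxy-bearing carbon) rather than to the vinylogous-ester carbonyl, which fixes the later C1–C6 connectivity; the new carbinol centre forms as a racemate and is destroyed in step 8.

Step 8
Reactants: 13 4-hydroxy-3-methoxy-4-[(Z)-octacos-2-en-3-yl]cyclobut-2-en-1-one
Product: 16 2-methoxy-5-methyl-6-pentacosylbenzene-1,4-diol, via dienylketene 14 (not isolated), via cyclohexa-2,4-dienone 15 (not isolated)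
Conditions: degassed toluene (0.02 M), 110 °C, Ar, 1–3 h
Reagents that add atoms: none
Why: Heating opens the strained cyclobutenone by thermal conrotatory 4π electrocyclic cleavage of its C1–C4 σ bond (a bond absent from the target) to dienylketene 14, and the electron-donating hydroxyl on C4 rotates outward (torquoselectivity), which places the alkenyl group inward, cis to the ketene across the new enol double bond. The ketene carbon then joins the CH(CH3) alkene terminus in a thermal disrotatory 6π electrocyclisation that closes the only ring of the target, the six-membered carbocycle, and forms what becomes the quinone C4–C5 bond; dienone 15 enolises at once to the aromatic hydroquinone, which makes the sequence irreversible. This is the Moore rearrangement of 4-alkenyl-4-hydroxycyclobutenones, an established route to hydroquinones. No stereocentre survives, since the carbinol centre of 13 and the transient sp3 centre of 15 are both erased, so the racemic nature of 13 and the alkene geometry do not affect the product. The step needs only outward rotation of the oxygen substituent, secured by the donor hydroxyl, and the correct substitution pattern, which was fixed in step 7 when C1 was bonded to C6 next to the methoxy carbon. The methyl on the alkene terminus points into the closing ring, which may slow closure but should not prevent it because the sp-hybridised ketene terminus is sterically undemanding.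

Step 9
Reactants: 16 2-methoxy-5-methyl-6-pentacosylbenzene-1,4-diol
Product: 17 2-methoxy-5-methyl-6-pentacosylcyclohexa-2,5-diene-1,4-dione (target)
Conditions: Ag2O (2.5 equiv), Na2SO4, Et2O–CH2Cl2, rt
Reagents that add atoms: none
Why: Silver(I) oxide is a mild two-electron oxidant that converts the electron-rich hydroquinone into the 1,4-benzoquinone without touching the methoxy group or the alkyl chain (hydroquinone–quinone oxidation).

**Compound list**

1 | (E)-but-2-enal (crotonaldehyde) | C/C=C/C=O | starting material
2 | (2R*,3S*)-2,3-dibromobutanal (racemic anti adduct, one enantiomer drawn) | C[C@H](Br)[C@H](Br)C=O | intermediate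
3 | (Z)-2-bromobut-2-enal | C/C=C(\Br)C=O | intermediate
4 | (Z)-2-bromobut-2-en-1-ol | C/C=C(\Br)CO | intermediate
5 | (Z)-1,2-dibromobut-2-ene | C/C=C(\Br)CBr | intermediate
6 | 1-bromotetracosane | CCCCCCCCCCCCCCCCCCCCCCCCBr | starting material
7 | tetracosylmagnesium bromide | CCCCCCCCCCCCCCCCCCCCCCCC[Mg]Br | intermediate
8 | (Z)-3-bromooctacos-2-ene | C/C=C(\Br)CCCCCCCCCCCCCCCCCCCCCCCCC | intermediate
9 | dimethyl squarate (3,4-dimethoxycyclobut-3-ene-1,2-dione) | COC1=C(OC)C(=O)C1=O | starting material
10 | 4-hydroxy-2,3-dimethoxycyclobut-2-en-1-one (racemic) | COC1=C(OC)C(O)C1=O | intermediate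
11 | 3-methoxycyclobut-3-ene-1,2-dione | COC1=CC(=O)C1=O | intermediate
12 | (E)-octacos-2-en-3-yllithium (Li cis to the C1 methyl) | C/C=C(\[Li])CCCCCCCCCCCCCCCCCCCCCCCCC | intermediate
13 | 4-hydroxy-3-methoxy-4-[(Z)-octacos-2-en-3-yl]cyclobut-2-en-1-one (racemic) | COC1=CC(=O)C1(O)/C(CCCCCCCCCCCCCCCCCCCCCCCCC)=C\C | intermediate
14 | (3Z,5Z)-4-hydroxy-3-methoxy-5-pentacosylhepta-1,3,5-trien-1-one (dienylketene) | O=C=C/C(OC)=C(O)\C(CCCCCCCCCCCCCCCCCCCCCCCCC)=C/C | intermediate
15 | 4-hydroxy-3-methoxy-6-methyl-5-pentacosylcyclohexa-2,4-dien-1-one (racemic) | O=C1C=C(OC)C(O)=C(CCCCCCCCCCCCCCCCCCCCCCCCC)C1C | intermediate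
16 | 2-methoxy-5-methyl-6-pentacosylbenzene-1,4-diol | COc1cc(O)c(C)c(CCCCCCCCCCCCCCCCCCCCCCCCC)c1O | intermediate
17 | 2-methoxy-5-methyl-6-pentacosylcyclohexa-2,5-diene-1,4-dione | CCCCCCCCCCCCCCCCCCCCCCCCCC1=C(C)C(=O)C=C(OC)C1=O | target

**Step count**

Total steps: 9. Longest linear sequence: 7 steps (steps 1, 2, 3, 4, 7, 8, 9 from crotonaldehyde); the squarate branch (steps 5 and 6) joins at step 7.

**Steps most likely to fail**

1. Step 8 (ring expansion). The dienylketene may be diverted before the 6π closure: partial inward rotation of the hydroxyl would lead to lactonisation through the enol oxygen, and ketene capture or oligomerisation becomes more competitive if the inward-pointing terminal methyl slows ring closure. The fallback abandons the electrocyclic cascade for radical alkylation of a preformed quinone; it sets out from 6 and returns at 17. Alkylation of diethyl malonate with 6 (NaOEt, EtOH–THF, reflux) would give diethyl 2-tetracosylmalonate F1. Saponification (KOH, aq. EtOH) would give 2-tetracosylmalonic acid F2, and heating (170 °C, neat) would give hexacosanoic acid F3. Teuber oxidation of commercial 2-methoxy-5-methylphenol (Fremy's salt, KH2PO4, aq. acetone) would supply 2-methoxy-5-methyl-1,4-benzoquinone F4. Silver-catalysed persulfate decarboxylation of F3 in the presence of F4 (AgNO3, (NH4)2S2O8, MeCN–H2O, 70–80 °C; Jacobsen–Torssell alkylation) would generate the pentacosyl radical. This nucleophilic radical should add at C6, the only unsubstituted carbon of the methyl-bearing double bond, because C3 is deactivated as the β-carbon of the enol ether. Reoxidation of the adduct radical would give 17 directly.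

2. Step 7 (exchange and addition). Bromine–lithium exchange may stay incomplete because the waxy C28 bromide precipitates at −78 °C, and warming to dissolve it invites proton transfer from, or over-addition to, the sensitive semisquarate. The fallback carries a short, freely soluble alkenyl partner through the same ring construction and appends the rest of the chain afterwards; it sets out from 5 and 11 and returns at 16. Coupling of 5 with commercial but-3-enylmagnesium bromide (Li2CuCl4 cat., THF, 0 °C) would give (Z)-3-bromoocta-2,7-diene F5, a mobile liquid that should exchange cleanly with t-BuLi at −78 °C. Addition to 11 as in step 7 would give 4-hydroxy-3-methoxy-4-[(2Z)-octa-2,7-dien-3-yl]cyclobut-2-en-1-one F6. Thermolysis as in step 8 should give 2-methoxy-5-methyl-6-(pent-4-en-1-yl)benzene-1,4-diol F7, and Ag2O oxidation 2-methoxy-5-methyl-6-(pent-4-en-1-yl)-1,4-benzoquinone F8. Cross-metathesis with excess commercial 1-docosene (Grubbs second-generation catalyst, CH2Cl2, 40 °C) would extend the chain to 2-methoxy-5-methyl-6-[(E)-pentacos-4-en-1-yl]-1,4-benzoquinone F9, whose alkene geometry is immaterial. Hydrogenation (H2, Pd/C, EtOAc) would saturate the chain and reduce the quinone, giving 16, which re-enters the route at step 9.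

3. Step 4 (allylic coupling). The cuprate may attack the γ-carbon (SN2′) and give the isomeric 2-bromo-3-methyl-1-alkene, which would be hard to separate from 8; a π-allyl copper intermediate could also scramble the geometry, and Wurtz homocoupling consumes the long-chain Grignard reagent. The fallback builds the C4–C5 bond by olefination so that the bromine position is fixed by construction; it sets out from 3 and 6 and returns at 8. Heating 6 with PPh3 (toluene, 110 °C) would give tetracosyltriphenylphosphonium bromide F10. Its ylide (NaHMDS, THF, −78 °C) and aldehyde 3 would give (2Z,4Z)-3-bromooctacosa-2,4-diene F11 by Wittig reaction. Diimide (2-nitrobenzenesulfonylhydrazide, Et3N, CH2Cl2, rt) should reduce the 1,2-disubstituted C4=C5 bond much faster than the trisubstituted bromoalkene and deliver 8.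

**Further compounds**

F1 | step 8 | diethyl 2-tetracosylmalonate | CCCCCCCCCCCCCCCCCCCCCCCCC(C(=O)OCC)C(=O)OCC
F2 | step 8 | 2-tetracosylmalonic acid | CCCCCCCCCCCCCCCCCCCCCCCCC(C(=O)O)C(=O)O
F3 | step 8 | hexacosanoic acid | CCCCCCCCCCCCCCCCCCCCCCCCCC(=O)O
F4 | step 8 | 2-methoxy-5-methylcyclohexa-2,5-diene-1,4-dione | COC1=CC(=O)C(C)=CC1=O
F5 | step 7 | (Z)-3-bromoocta-2,7-diene | C/C=C(\Br)CCCC=C
F6 | step 7 | 4-hydroxy-3-methoxy-4-[(2Z)-octa-2,7-dien-3-yl]cyclobut-2-en-1-one (racemic) | COC1=CC(=O)C1(O)/C(CCCC=C)=C\C
F7 | step 7 | 2-methoxy-5-methyl-6-(pent-4-en-1-yl)benzene-1,4-diol | COc1cc(O)c(C)c(CCCC=C)c1O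
F8 | step 7 | 2-methoxy-5-methyl-6-(pent-4-en-1-yl)cyclohexa-2,5-diene-1,4-dione | C=CCCCC1=C(C)C(=O)C=C(OC)C1=O
F9 | step 7 | 2-methoxy-5-methyl-6-[(E)-pentacos-4-en-1-yl]cyclohexa-2,5-diene-1,4-dione | CCCCCCCCCCCCCCCCCCCC/C=C/CCCC1=C(C)C(=O)C=C(OC)C1=O
F10 | step 4 | tetracosyltriphenylphosphonium bromide | CCCCCCCCCCCCCCCCCCCCCCCC[P+](c1ccccc1)(c1ccccc1)c1ccccc1.[Br-]
F11 | step 4 | (2Z,4Z)-3-bromooctacosa-2,4-diene | C/C=C(\Br)/C=C\CCCCCCCCCCCCCCCCCCCCCCC
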